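## Structural features

24-nor-Spiculoic acid B is a trans-fused tetrahydroindene. Ring A is a cyclopentene, C1(Et)=C2H–C3H(Me)–C4H–C9H, and ring B a cyclohexene, C4–C5(Me)=C6H–C7–C8–C9; they share the C4–C9 bond, with H-4 and H-9 on opposite faces (C10 is the carboxyl carbon on C8). Five stereocentres stand in one unbroken row, C3–C4–C9–C8–C7. C7 (ethyl, E-styryl) and C8 (methyl, carboxyl) are adjacent all-carbon quaternary centres, and the carboxyl is cis to H-9 and to the styryl group. In ring A the C3 methyl is trans to the C4–C5 bond, so C3/C4/C9 are all-trans. Fragile points are the doubly allylic C7 with its styryl arm (acid- and radical-sensitive), two trisubstituted ring alkenes that must not migrate, and a neopentyl carboxyl that is hard to unmask late. The real difficulty is the quaternary pair C7/C8 and its relation to the trans ring fusion. The key step uses ring A: the C1=C2 bond is read as the trace of an sp2 radical at C1, and C9 as the β-carbon of a 2-methylpropenoate that already holds C8, so a 5-exo closure makes C1–C9 and sets C9 from the C3/C4 pair.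

## Logic of the disconnections

32 ⇒ 29. Cut: C7–C8, with C5=C6 moved back to C6=C7 and the C5–O bond restored (retro-[3,3]). Reason: a sigmatropic shift is the most dependable way to join two fully substituted carbons with relay of configuration. Gain: ring B and both quaternary centres vanish; 29 has one tertiary carbinol instead. Demand: inside the bicyclic frame the shift can only pass through a boat-like array, so C5 must be S (dienyl cis to H-4) and C6=C7 must be E; C8 of 29 need not be defined.

29 ⇒ 21 + 25. Cut: C5–C6 and the lactone C10–O bond. Reason: the styryl-diene arm can be made apart with fixed geometry and joined late. Gain: convergence; 21 contains ring A only. Demand: an alkenyl metal that adds to the ketone and not the ester of 21, keeps its geometry, and enters on the correct face of C5; the alkoxide must then close the ring.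

25 ⇒ 23 ⇒ 22. Cut: the C7–ethyl and C6–I bonds (syn addition across the alkyne of 23), then one alkyne carbon. Reason: a syn carbometalation fixes the trisubstituted alkene geometry in one operation. Gain: a commercial aldehyde. Demand: syn- and regioselective addition, and iodination with retention.

21 ⇒ 20. Change at C5 only: ketone back to dioxolane. Reason: with C5 masked, H-4 is not acidic while C9 is an aldehyde or part of an enoate. Gain: configurational safety rather than simplicity. Demand: hydrolysis mild enough for the ester and alkene.

20 ⇒ 19. Cut: C1–C9. Reason: C1=C2 is the footprint of an alkenyl radical, and C9 sits β to an ester, the best radical acceptor in the molecule. Gain: ring A opens to an acyclic chain with only the C3/C4 pair. Demand: cyclisation faster than reduction, 5-exo regiochemistry, and control of C9 by C3 and C4.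

19 ⇒ 14 + 15. Cut: C1=C2. Reason: a Wittig reaction places bromine and ethyl on C1 in one step, and the alkene geometry is irrelevant. Gain: an aldehyde and a commercial phosphonium salt. Demand: a short-lived α-bromo ylide must meet a hindered, epimerisable aldehyde.

14 ⇒ 12. The C2 aldehyde is traced back to the C2=C alkene of a propenyl group. Reason: that group is what the rearrangement below delivers. Gain: no protecting group is needed. Demand: cleavage of the electron-rich alkene beside the enoate.

12 ⇒ 9 + 10. Cut: C8=C9. Reason: a stabilised Wittig reaction gives the E enoate and brings in C8, its methyl and C10. Gain: a primary alcohol and a commercial ylide. Demand: the intermediate aldehyde 11 must not epimerise at C4.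

9 ⇒ 8 ⇒ 5. Reduction level change at C9, then cut C3–C4 with the ester C–O bond restored (retro-[3,3]). Reason: one chair transition state sets C3 and C4 together from a single carbinol centre. Gain: an achiral acid and a five-carbon allylic alcohol. Demand: the enolate geometry with the ketal carbon cis to O–metal, and no β-elimination of the ketal.

5 ⇒ 4 + 2; 4 ⇐ 3; 2 ⇐ 1. Cut: the ester C–O bond; 4 comes from 3 by hydrolysis and 2 from 1 by resolution. Gain: commercial materials only. Demand: high enantiomeric purity of 2, the sole source of absolute configuration.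

## Other disconnections considered

Alternative 1: The cut is C6–C7 in ring B. Precursor A1 has a Z-alkenyl iodide at C6, the quaternary C8 in place carrying the alkene C7(Et)=CH–CH2Ph, and C1 still a ketone. With Pd(OAc)2, a bisphosphine and Ag3PO4, the C6–I bond adds to zerovalent palladium, the alkene inserts 6-exo to form C6–C7 and ring B, and β-hydride elimination from the benzylic CH2 gives the E-styryl group of A2.
- In favour: C7 is made in a catalytic, tin-free step that also supplies the styryl geometry. On the styryl alkene this route is the better one, since no preformed dienyl metal is needed.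
- Against: C8 must already be a quaternary stereocentre and is then the only element controlling the alkene face; with methyl and ester of similar size this control is uncertain. A2 still needs C1=O turned into C1(Et)=C2 (enol triflate, then ethyl coupling), and a trans-fused hydrindanone with an enolisable H-9 tends to go cis.
- Comparison: it attacks the quaternary problem more directly. Both plans rest on one diastereoselective ring closure, but here control must cross a quaternary carbon, whereas in the chosen plan the controlling centres are adjacent. It is no shorter, because C8 and the C1=C2 unit need separate operations.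

Alternative 2: The cut is C7–C8 with the C5–O bond restored. The silyl ketene acetal of δ-lactone A3 (identical with 29) rearranges on warming to silyl ester A4 (identical with 31).
- In favour: it makes both quaternary centres, ring B and the C5=C6 alkene in one stereospecific step. As a single disconnection it removes more complexity than the radical closure and is the better one on that measure; the chosen plan uses it as its last step, so on the C7–C8 bond the two plans are equal.
- Against, as the organising step: the whole stereochemical burden moves to A3 (C5 configuration, E geometry at C6=C7), and the all-trans ring A is presupposed without a way to make it. The boat-like transition state is strained by the trans fusion, and the tertiary dienylic C–O bond can ionise.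
- Comparison: the chosen plan treats this step as a user of stereochemical information and puts the strategic weight on the step that creates ring A and C9. With ring A made otherwise the step count would not fall.

Alternative 3: The cut removes C2 from ring A (C1=C2 and C2–C3). Precursor A5 is the complete ring B with a propionyl group on C9 and an ethyl group on C4. Me3SiC(Li)N2 converts the ketone into the alkylidene carbene at C2, which inserts into a C–H bond of the CH2 of the C4 ethyl group, giving A6.
- In favour: ring A and its alkene are made last, tin-free, from a one-carbon reagent, with the C1 ethyl already present and no C8 epimer question. On reagent toxicity and on the number of operations spent on ring A this is the better plan.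
- Against: C3 arises from a prochiral CH2, and the choice of hydrogen depends only on a strained trans-fused insertion geometry. The C8 methyl offers competing 1,5 C–H bonds, the ketone is flanked by C8 and C9 so enolisation may win, and ring B with four stereocentres must first be built by an unrelated method.
- Comparison: in the chosen plan C3 and C4 come together from a chair rearrangement and C9 follows under their control, a firmer basis. Step economy is comparable only if a short route to A5 exists.

Key step: step 9

Remark 1: C8 of 20, 21, 28 and 29 forms as a mixture of epimers; names and SMILES show one epimer (S as drawn), and both are carried on because C8 becomes trigonal in 30.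
Remark 2: commercial 1 and 22 are taken as pure E isomers. The structures of 19 and 20 were checked atom by atom against 32; connectivity and the configurations at C3, C4 and C9 agree, and no correction was needed.

## Steps

Step 1
Reactants: 1 racemic (E)-pent-3-en-2-ol
Product: 2 (2S,3E)-pent-3-en-2-ol
Conditions: immobilised Candida antarctica lipase B, vinyl acetate, MTBE, rt, run to just past half conversion; separation from the acetate
Reagents that add atoms: none
Why: Lipase-catalysed kinetic resolution; for a methyl carbinol whose larger group is an alkenyl group the enzyme should acetylate the (R)-enantiomer, so the alcohol left over is (S). This carbinol is the only source of absolute configuration for C3 and C4.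

Step 2
Reactants: 3 ethyl 2-(2-methyl-1,3-dioxolan-2-yl)acetate
Product: 4 2-(2-methyl-1,3-dioxolan-2-yl)acetic acid
Conditions: LiOH, THF–H2O, rt; then 1 M HCl to pH 4, 0 °C
Reagents that add atoms: lithium hydroxide, [Li+].[OH-]
Why: Ester saponification; the dioxolane is inert to hydroxide, and brief cold acidification avoids ketal loss and decarboxylation.

Step 3
Reactants: 4 2-(2-methyl-1,3-dioxolan-2-yl)acetic acid; 2 (2S,3E)-pent-3-en-2-ol
Product: 5 (2S,3E)-pent-3-en-2-yl 2-(2-methyl-1,3-dioxolan-2-yl)acetate
Conditions: EDC·HCl, DMAP (cat.), CH2Cl2, 0 °C → rt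
Reagents that add atoms: none
Why: Steglich esterification; acylation occurs at oxygen, so the carbinol configuration is kept and no allylic transposition is expected under neutral conditions.

Step 4
Reactants: 5 (2S,3E)-pent-3-en-2-yl 2-(2-methyl-1,3-dioxolan-2-yl)acetate
Product: 8 (2R,3R,4E)-3-methyl-2-(2-methyl-1,3-dioxolan-2-yl)hex-4-enoic acid, via silyl ketene acetal 6 (not isolated), via trimethylsilyl ester 7 (not isolated)
Conditions: LiN(i-Pr)2, Me3SiCl (in situ), THF–DMPU, −78 °C → rt; aqueous citric acid
Reagents that add atoms: none
Why: Ireland–Claisen rearrangement: deprotonation with DMPU present should give the enolate with the ketal carbon cis to O–Li (chelation by a ketal oxygen favours the same geometry), trapped at once as (Z)-silyl ketene acetal 6, which limits β-elimination of the ketal oxygen. The chair transition state with the carbinol methyl equatorial transfers the (S) centre to the new C3–C4 bond, giving the 2,3-syn acid with both centres R and an E-propenyl group whose outer carbon is removed in step 7; aqueous acid cleaves silyl ester 7.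

Step 5
Reactants: 8 (2R,3R,4E)-3-methyl-2-(2-methyl-1,3-dioxolan-2-yl)hex-4-enoic acid
Product: 9 (2S,3R,4E)-3-methyl-2-(2-methyl-1,3-dioxolan-2-yl)hex-4-en-1-ol
Conditions: LiAlH4, THF, 0 °C → rt; H2O/NaOH work-up
Reagents that add atoms: none
Why: Hydride reduction of the acid to the primary alcohol; ketal, alkene and both stereocentres are untouched (the descriptor at C2 changes only through priorities).

Step 6
Reactants: 9 (2S,3R,4E)-3-methyl-2-(2-methyl-1,3-dioxolan-2-yl)hex-4-en-1-ol; 10 methyl 2-(triphenylphosphoranylidene)propanoate
Product: 12 methyl (2E,4S,5R,6E)-2,5-dimethyl-4-(2-methyl-1,3-dioxolan-2-yl)octa-2,6-dienoate, via aldehyde 11 (not isolated)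
Conditions: TEMPO (cat.), PhI(OAc)2, CH2Cl2, rt; then 10, 40 °C
Reagents that add atoms: none
Why: TEMPO (oxoammonium) oxidation of the primary alcohol, then a Wittig reaction with the stabilised ylide in the same flask, which should give the E trisubstituted enoate. The β-ketal aldehyde 11 is not isolated, and the medium is too weakly basic to epimerise C4 or open the ketal.

Step 7
Reactants: 12 methyl (2E,4S,5R,6E)-2,5-dimethyl-4-(2-methyl-1,3-dioxolan-2-yl)octa-2,6-dienoate
Product: 14 methyl (2E,4R,5S)-2,5-dimethyl-4-(2-methyl-1,3-dioxolan-2-yl)-6-oxohex-2-enoate, via syn-diol 13 (not isolated)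
Conditions: OsO4 (cat.), NaIO4, 2,6-lutidine, dioxane–H2O, rt
Reagents that add atoms: sodium periodate, [Na+].[O-]I(=O)(=O)=O (oxygen relayed through OsO4, O=[Os](=O)(=O)=O)
Why: Lemieux–Johnson cleavage: OsO4 should dihydroxylate the electron-rich 1,2-disubstituted propenyl group much faster than the conjugated, trisubstituted, hindered enoate, and periodate cleaves diol 13 to the aldehyde with loss of acetaldehyde. The lutidine buffer protects the α-stereocentre.

Step 8
Reactants: 14 methyl (2E,4R,5S)-2,5-dimethyl-4-(2-methyl-1,3-dioxolan-2-yl)-6-oxohex-2-enoate; 15 propyltriphenylphosphonium bromide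
Product: 19 methyl (2E,4S,5S,6Z)-7-bromo-2,5-dimethyl-4-(2-methyl-1,3-dioxolan-2-yl)nona-2,6-dienoate, via propylidene ylide 16 (not isolated), via bromophosphonium salt 17 (not isolated), via bromo ylide 18 (not isolated)
Conditions: 15, n-BuLi, THF, 0 °C; Br2, −78 °C; NaN(SiMe3)2, −78 → −40 °C; then 14, −78 °C → rt
Reagents that add atoms: bromine, BrBr
Why: Wittig reaction of an α-bromo ylide made in the flask by bromination of 16 and deprotonation of 17; it should give mainly the Z bromoalkene (bromine cis to C3), and any E isomer is equally useful because step 9 erases this geometry. Adding the aldehyde cold to the preformed ylide minimises enolisation at the α-stereocentre.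

Step 9
Reactants: 19 methyl (2E,4S,5S,6Z)-7-bromo-2,5-dimethyl-4-(2-methyl-1,3-dioxolan-2-yl)nona-2,6-dienoate
Product: 20 methyl 2-[(1S,4R,5S)-2-ethyl-4-methyl-5-(2-methyl-1,3-dioxolan-2-yl)cyclopent-2-en-1-yl]propanoate
Conditions: Bu3SnH, AIBN (cat.), PhH (0.01 M), 80 °C, slow addition of the stannane
Reagents that add atoms: none
Why: Tin hydride radical chain: Bu3Sn• abstracts bromine from 19 to give the σ-type alkenyl radical at C1, which adds to C9, the β-carbon of the methacrylate unit, and the tertiary α-ester radical at C8 is then reduced by the stannane. The closest known reaction type is the tin hydride-mediated 5-exo cyclisation of alkenyl radicals onto α,β-unsaturated esters. Ring A closes in the 5-exo-trig mode (C1–C9), and since the radical carbon keeps its double bond the alkene is left endocyclic at C1=C2 with no regiochemical choice. The one new ring stereocentre, C9, is set in a chair-like transition state with the C3 methyl and the bulky C4 dioxolanyl arm pseudo-equatorial, so the C8 side chain ends trans to C4 and cis to the C3 methyl; 1,3-allylic strain between H-4 and the enoate methyl fixes the rotamer about C4–C9 and reinforces this. Cyclisation must outrun hydrogen transfer to the alkenyl radical, which high dilution with slow stannane addition and the polarity match (nucleophilic sp2 radical, electron-poor β-carbon) secure; the same polarity and the stability of the C8 radical exclude 6-endo attack. The alkenyl radical inverts faster than it cyclises, so both bromoalkene isomers converge, and the cyclised radical is a stabilised tertiary one, so the homoallyl-to-cyclopropylcarbinyl shift that can enlarge such rings is uphill. C8 forms as a mixture of epimers, which is harmless because C8 is planarised in step 14.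

Step 10
Reactants: 20 methyl 2-[(1S,4R,5S)-2-ethyl-4-methyl-5-(2-methyl-1,3-dioxolan-2-yl)cyclopent-2-en-1-yl]propanoate
Product: 21 methyl 2-[(1S,4R,5S)-5-acetyl-2-ethyl-4-methylcyclopent-2-en-1-yl]propanoate
Conditions: 1 M HCl, THF, rt
Reagents that add atoms: water, O
Why: Acid-catalysed hydrolysis of the dioxolane; C4 becomes enolisable, but the all-trans arrangement of ring A is the thermodynamically preferred one, and ester and alkene are stable to dilute acid at room temperature.

Step 11
Reactants: 22 (E)-cinnamaldehyde
Product: 23 [(1E)-but-1-en-3-yn-1-yl]benzene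
Conditions: Me3SiCHN2, LiN(i-Pr)2, THF, −78 °C → rt
Reagents that add atoms: trimethylsilyldiazomethane, C[Si](C)(C)C=[N+]=[N-]
Why: Colvin rearrangement: addition of lithiated trimethylsilyldiazomethane, Peterson-type elimination and 1,2-hydrogen shift of the alkylidene carbene give the terminal alkyne with the E-styryl geometry untouched.

Step 12
Reactants: 23 [(1E)-but-1-en-3-yn-1-yl]benzene
Product: 25 [(1E,3E)-3-ethyl-4-iodobuta-1,3-dien-1-yl]benzene, via dienylcopper 24 (not isolated)
Conditions: EtMgBr, CuBr·SMe2, Et2O–Me2S, −45 °C; 23, −25 °C; I2, THF, −78 → 0 °C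
Reagents that add atoms: ethylmagnesium bromide, CC[Mg]Br; iodine, II
Why: Carbocupration of a terminal alkyne: ethylcopper adds syn, ethyl to the internal and copper to the terminal carbon, and iodine replaces copper in 24 with retention. Iodine therefore ends cis to ethyl and trans to the styryl group, the (1E,3E) geometry that step 14 turns into the C7 configuration.

Step 13
Reactants: 21 methyl 2-[(1S,4R,5S)-5-acetyl-2-ethyl-4-methylcyclopent-2-en-1-yl]propanoate; 25 [(1E,3E)-3-ethyl-4-iodobuta-1,3-dien-1-yl]benzene
Product: 29 (1S,4S,4aS,7R,7aS)-5-ethyl-1-[(1E,3E)-2-ethyl-4-phenylbuta-1,3-dien-1-yl]-1,4,7-trimethyl-4,4a,7,7a-tetrahydrocyclopenta[c]pyran-3(1H)-one, via dienyllithium 26 (not isolated), via dienylcerium dichloride 27 (not isolated), via cerium alkoxide 28 (not isolated)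
Conditions: 25, t-BuLi (2 equiv), Et2O, −78 °C; CeCl3, THF, −78 °C; then 21, −78 °C → rt
Reagents that add atoms: none
Why: Iodine–lithium exchange with retention and transmetalation give a weakly basic organocerium that should add to the ketone and not to the ester; the tertiary alkoxide 28 then closes the δ-lactone by acyl transfer with loss of methoxide. C5 should be set by attack past H-4, anti to the C9 branch, on the rotamer in which trivalent cerium bridges the ketone and ester oxygens (the geometry that leads on to ring closure), which puts the dienyl group cis to H-4 (S at C5). Selectivity is expected to be moderate at best, and the C5 epimer must be removed here because it would lead to the C7/C8 diastereomer.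

Step 14
Reactants: 29 (1S,4S,4aS,7R,7aS)-5-ethyl-1-[(1E,3E)-2-ethyl-4-phenylbuta-1,3-dien-1-yl]-1,4,7-trimethyl-4,4a,7,7a-tetrahydrocyclopenta[c]pyran-3(1H)-one
Product: 32 24-nor-spiculoic acid B, via silyl ketene acetal 30 (not isolated), via trimethylsilyl ester 31 (not isolated)
Conditions: LiN(i-Pr)2, Me3SiCl–Et3N (in situ), THF, −78 °C; PhMe, 105 °C; then 1 M HCl–THF, rt
Reagents that add atoms: none
Why: Ireland–Claisen rearrangement in its ring-contracting form: in 30 the ketene acetal can reach C7 only through a boat-like transition state in which C8 bonds on the ring face that carries the dienyl group, so the C5 configuration is relayed to C8 (carboxyl cis to H-9), and the E substituent of C6=C7 (styryl) ends cis to the carboxyl, which fixes C7. C5–O breaks as C7–C8 forms, ring B appears with its C5=C6 bond, and mild acid cleaves silyl ester 31.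

## Compound list

1 | racemic (E)-pent-3-en-2-ol | C/C=C/C(C)O | starting material
2 | (2S,3E)-pent-3-en-2-ol | C/C=C/[C@H](C)O | intermediate
3 | ethyl 2-(2-methyl-1,3-dioxolan-2-yl)acetate | CCOC(=O)CC1(C)OCCO1 | starting material
4 | 2-(2-methyl-1,3-dioxolan-2-yl)acetic acid | OC(=O)CC1(C)OCCO1 | intermediate
5 | (2S,3E)-pent-3-en-2-yl 2-(2-methyl-1,3-dioxolan-2-yl)acetate | C/C=C/[C@H](C)OC(=O)CC1(C)OCCO1 | intermediate
6 | (Z)-O-trimethylsilyl ketene acetal of 5 (ketal carbon cis to OSiMe3) | C/C=C/[C@H](C)O/C(O[Si](C)(C)C)=C/C1(C)OCCO1 | intermediate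
7 | trimethylsilyl (2R,3R,4E)-3-methyl-2-(2-methyl-1,3-dioxolan-2-yl)hex-4-enoate | C/C=C/[C@@H](C)[C@H](C1(C)OCCO1)C(=O)O[Si](C)(C)C | intermediate
8 | (2R,3R,4E)-3-methyl-2-(2-methyl-1,3-dioxolan-2-yl)hex-4-enoic acid | C/C=C/[C@@H](C)[C@H](C1(C)OCCO1)C(=O)O | intermediate
9 | (2S,3R,4E)-3-methyl-2-(2-methyl-1,3-dioxolan-2-yl)hex-4-en-1-ol | C/C=C/[C@@H](C)[C@H](C1(C)OCCO1)CO | intermediate
10 | methyl 2-(triphenylphosphoranylidene)propanoate | COC(=O)C(C)=P(c1ccccc1)(c1ccccc1)c1ccccc1 | starting material
11 | (2S,3R,4E)-3-methyl-2-(2-methyl-1,3-dioxolan-2-yl)hex-4-enal | C/C=C/[C@@H](C)[C@H](C1(C)OCCO1)C=O | intermediate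
12 | methyl (2E,4S,5R,6E)-2,5-dimethyl-4-(2-methyl-1,3-dioxolan-2-yl)octa-2,6-dienoate | C/C=C/[C@@H](C)[C@H](C1(C)OCCO1)/C=C(\C)C(=O)OC | intermediate
13 | methyl (2E,4R,5S)-6,7-dihydroxy-2,5-dimethyl-4-(2-methyl-1,3-dioxolan-2-yl)oct-2-enoate (syn-diol, both facial isomers, carbinol centres not drawn) | CC(O)C(O)[C@@H](C)[C@H](C1(C)OCCO1)/C=C(\C)C(=O)OC | intermediate
14 | methyl (2E,4R,5S)-2,5-dimethyl-4-(2-methyl-1,3-dioxolan-2-yl)-6-oxohex-2-enoate | O=C[C@@H](C)[C@H](C1(C)OCCO1)/C=C(\C)C(=O)OC | intermediate
15 | propyltriphenylphosphonium bromide | CCC[P+](c1ccccc1)(c1ccccc1)c1ccccc1.[Br-] | starting material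
16 | propylidenetriphenylphosphorane | CCC=P(c1ccccc1)(c1ccccc1)c1ccccc1 | intermediate
17 | (1-bromopropyl)triphenylphosphonium bromide (racemic) | CCC(Br)[P+](c1ccccc1)(c1ccccc1)c1ccccc1.[Br-] | intermediate
18 | (1-bromopropylidene)triphenylphosphorane | CCC(Br)=P(c1ccccc1)(c1ccccc1)c1ccccc1 | intermediate
19 | methyl (2E,4S,5S,6Z)-7-bromo-2,5-dimethyl-4-(2-methyl-1,3-dioxolan-2-yl)nona-2,6-dienoate | CC/C(Br)=C/[C@@H](C)[C@H](C1(C)OCCO1)/C=C(\C)C(=O)OC | intermediate
20 | methyl 2-[(1S,4R,5S)-2-ethyl-4-methyl-5-(2-methyl-1,3-dioxolan-2-yl)cyclopent-2-en-1-yl]propanoate (C2 of the propanoate epimeric, drawn 2S) | CCC1=C[C@@H](C)[C@H](C2(C)OCCO2)[C@H]1[C@H](C)C(=O)OC | intermediate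
21 | methyl 2-[(1S,4R,5S)-5-acetyl-2-ethyl-4-methylcyclopent-2-en-1-yl]propanoate (C2 of the propanoate epimeric, drawn 2S) | CCC1=C[C@@H](C)[C@H](C(C)=O)[C@H]1[C@H](C)C(=O)OC | intermediate
22 | (E)-cinnamaldehyde | O=C/C=C/c1ccccc1 | starting material
23 | [(1E)-but-1-en-3-yn-1-yl]benzene | C#C/C=C/c1ccccc1 | intermediate
24 | [(1E,3E)-2-ethyl-4-phenylbuta-1,3-dien-1-yl]copper | [Cu]/C=C(\CC)/C=C/c1ccccc1 | intermediate
25 | [(1E,3E)-3-ethyl-4-iodobuta-1,3-dien-1-yl]benzene | I/C=C(\CC)/C=C/c1ccccc1 | intermediate
26 | [(1E,3E)-2-ethyl-4-phenylbuta-1,3-dien-1-yl]lithium | [Li]/C=C(\CC)/C=C/c1ccccc1 | intermediate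
27 | dichloro[(1E,3E)-2-ethyl-4-phenylbuta-1,3-dien-1-yl]cerium | Cl[Ce](Cl)/C=C(\CC)/C=C/c1ccccc1 | intermediate
28 | methyl 2-{(1S,4R,5S)-2-ethyl-5-[(2S,3E,5E)-4-ethyl-2-oxido-6-phenylhexa-3,5-dien-2-yl]-4-methylcyclopent-2-en-1-yl}propanoate, cerium alkoxide (drawn as the anion) | CCC1=C[C@@H](C)[C@H]([C@](C)([O-])/C=C(\CC)/C=C/c2ccccc2)[C@H]1[C@H](C)C(=O)OC | intermediate
29 | (1S,4S,4aS,7R,7aS)-5-ethyl-1-[(1E,3E)-2-ethyl-4-phenylbuta-1,3-dien-1-yl]-1,4,7-trimethyl-4,4a,7,7a-tetrahydrocyclopenta[c]pyran-3(1H)-one (C4 epimeric, drawn 4S; dienyl cis to H-7a) | CCC1=C[C@@H](C)[C@H]2[C@H]1[C@H](C)C(=O)O[C@]2(C)/C=C(\CC)/C=C/c1ccccc1 | intermediate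
30 | O-trimethylsilyl ketene acetal of 29 (C3=C4 double bond, OSiMe3 on C3; other centres as in 29) | CCC1=C[C@@H](C)[C@H]2[C@H]1C(C)=C(O[Si](C)(C)C)O[C@]2(C)/C=C(\CC)/C=C/c1ccccc1 | intermediate
31 | trimethylsilyl (1R,3aR,4R,5S,7aS)-3,5-diethyl-1,4,7-trimethyl-5-[(E)-2-phenylethenyl]-3a,4,5,7a-tetrahydro-1H-indene-4-carboxylate | CCC1=C[C@@H](C)[C@@H]2C(C)=C[C@@](/C=C/c3ccccc3)(CC)[C@](C)(C(=O)O[Si](C)(C)C)[C@@H]12 | intermediate
32 | 24-nor-spiculoic acid B, (1R,3aR,4R,5S,7aS)-3,5-diethyl-1,4,7-trimethyl-5-[(E)-2-phenylethenyl]-3a,4,5,7a-tetrahydro-1H-indene-4-carboxylic acid | CCC1=C[C@@H](C)[C@@H]2C(C)=C[C@@](/C=C/c3ccccc3)(CC)[C@](C)(C(=O)O)[C@@H]12 | target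

## Step count and least certain steps

Total step count: 14. Longest linear sequence: 11 steps (3 → 4 → 5 → 8 → 9 → 12 → 14 → 19 → 20 → 21 → 29 → 32; steps 2–10, 13 and 14).

Step 9 (key step). What may go wrong: hydrogen transfer from the stannane to the alkenyl radical before it closes, or erosion of the facial preference at C9 at 80 °C, because the flat sp2 radical centre narrows the gap between chair-like and boat-like closures. Fallback (polar closure): setting out from 14, the Wittig step is repeated with iodine in place of bromine. Ylide 16 and iodine give (1-iodopropyl)triphenylphosphonium iodide F1, NaN(SiMe3)2 gives (1-iodopropylidene)triphenylphosphorane F2, and condensation with 14 gives the iodoalkene F3. F3 is treated with n-BuLi in THF at −100 °C, where iodine–lithium exchange outruns attack on the ester and the alkenyllithium adds intramolecularly to the enoate (anionic 5-exo conjugate addition). Protonation of the ester enolate returns the route at 20.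

Step 14. What may go wrong: heterolysis of the tertiary, doubly allylic C5–O bond of 30 (elimination to trienes or loss of the stereochemical relay), competing with a rearrangement slowed by the strained boat-like transition state and by contact between the C7 ethyl group and ring A. Incomplete enolisation at the hindered C8–H is a second possibility. Fallback (open-chain Claisen rearrangement, then ring closure by metathesis): setting out from 21, Wittig methylenation (Ph3P=CH2, THF) gives the isopropenyl ester F4 and LiOH the isopropenyl acid F5. Dienyllithium 26 and paraformaldehyde give the dienol F6, and carbodiimide coupling of F5 with F6 gives the allylic ester F7. LiN(i-Pr)2/Me3SiCl converts F7 into the silyl ketene acetal F8, whose Ireland–Claisen rearrangement through an unconstrained chair gives the silyl ester F9 and, after hydrolysis, the triene acid F10, with the C7–C8 bond made and a vinyl group on C7. Ring-closing metathesis of the isopropenyl and vinyl groups of F10 with the second-generation Grubbs catalyst, RuCl2(=CHPh)(H2IMes)(PCy3), closes ring B at C5=C6 and returns the route at 32. Stereocontrol at C7/C8 is weaker here (it rests on ketene acetal geometry and on C9), so separation of diastereomers at F10 is to be expected.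

Step 13. What may go wrong: poor or reversed facial selectivity at C5, because the two ring carbons flanking the acetyl group (C3 and C9) differ little near the carbonyl and bridging of the two carbonyl groups by cerium is not assured. Slow ring closure of the hindered alkoxide is a lesser concern. Fallback (carboxylate-anchored addition with separate ring closure): setting out from 21, LiOH gives the keto acid F11. Its sodium salt (NaH, THF) is treated with 27; the carboxylate now binds the metal firmly on the C9 side, so the ketone is held in the pre-lactone rotamer and attacked past H-4, giving the hydroxy acid F12. Carbodiimide/DMAP lactonisation of F12 returns the route at 29.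

## Further compounds

F1 | step 9 | (1-iodopropyl)triphenylphosphonium iodide (racemic) | CCC(I)[P+](c1ccccc1)(c1ccccc1)c1ccccc1.[I-]
F2 | step 9 | (1-iodopropylidene)triphenylphosphorane | CCC(I)=P(c1ccccc1)(c1ccccc1)c1ccccc1
F3 | step 9 | methyl (2E,4S,5S,6Z)-7-iodo-2,5-dimethyl-4-(2-methyl-1,3-dioxolan-2-yl)nona-2,6-dienoate | CC/C(I)=C/[C@@H](C)[C@H](C1(C)OCCO1)/C=C(\C)C(=O)OC
F4 | step 14 | methyl 2-[(1S,4R,5S)-2-ethyl-4-methyl-5-(prop-1-en-2-yl)cyclopent-2-en-1-yl]propanoate (C2 epimeric, drawn 2S) | CCC1=C[C@@H](C)[C@H](C(C)=C)[C@H]1[C@H](C)C(=O)OC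
F5 | step 14 | 2-[(1S,4R,5S)-2-ethyl-4-methyl-5-(prop-1-en-2-yl)cyclopent-2-en-1-yl]propanoic acid (C2 epimeric, drawn 2S) | CCC1=C[C@@H](C)[C@H](C(C)=C)[C@H]1[C@H](C)C(=O)O
F6 | step 14 | (2E,4E)-3-ethyl-5-phenylpenta-2,4-dien-1-ol | OC/C=C(\CC)/C=C/c1ccccc1
F7 | step 14 | (2E,4E)-3-ethyl-5-phenylpenta-2,4-dien-1-yl ester of F5 | CCC1=C[C@@H](C)[C@H](C(C)=C)[C@H]1[C@H](C)C(=O)OC/C=C(\CC)/C=C/c1ccccc1
F8 | step 14 | O-trimethylsilyl ketene acetal of F7 (ketene acetal geometry not controlled) | CCC1=C[C@@H](C)[C@H](C(C)=C)[C@H]1C(C)=C(O[Si](C)(C)C)OC/C=C(\CC)/C=C/c1ccccc1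
F9 | step 14 | trimethylsilyl ester of F10 | CCC1=C[C@@H](C)[C@H](C(C)=C)[C@H]1[C@@](C)(C(=O)O[Si](C)(C)C)[C@@](C=C)(CC)/C=C/c1ccccc1
F10 | step 14 | (2R,3R,4E)-3-ethenyl-3-ethyl-2-[(1R,4R,5S)-2-ethyl-4-methyl-5-(prop-1-en-2-yl)cyclopent-2-en-1-yl]-2-methyl-5-phenylpent-4-enoic acid (C7 and C8 as in the target) | CCC1=C[C@@H](C)[C@H](C(C)=C)[C@H]1[C@@](C)(C(=O)O)[C@@](C=C)(CC)/C=C/c1ccccc1
F11 | step 13 | 2-[(1S,4R,5S)-5-acetyl-2-ethyl-4-methylcyclopent-2-en-1-yl]propanoic acid (C2 epimeric, drawn 2S) | CCC1=C[C@@H](C)[C@H](C(C)=O)[C@H]1[C@H](C)C(=O)O
F12 | step 13 | 2-{(1S,4R,5S)-2-ethyl-5-[(2S,3E,5E)-4-ethyl-2-hydroxy-6-phenylhexa-3,5-dien-2-yl]-4-methylcyclopent-2-en-1-yl}propanoic acid (C2 epimeric, drawn 2S) | CCC1=C[C@@H](C)[C@H]([C@](C)(O)/C=C(\CC)/C=C/c2ccccc2)[C@H]1[C@H](C)C(=O)O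
A1 | alternative 1 | Heck precursor: cyclopentanone with Z-iodoalkenyl group on C4 and (E)-C7(Et)=CH–CH2Ph on quaternary C8 (C3, C4, C8, C9 as in the target) | O=C1C[C@@H](C)[C@H](/C(C)=C\I)[C@H]1[C@@](C)(C(=O)OC)/C(CC)=C/Cc1ccccc1
A2 | alternative 1 | cyclohexene-fused cyclopentanone methyl ester (C1 ketone) | O=C1C[C@@H](C)[C@@H]2C(C)=C[C@@](/C=C/c3ccccc3)(CC)[C@](C)(C(=O)OC)[C@@H]12
A3 | alternative 2 | dienyl δ-lactone (same compound as 29) | CCC1=C[C@@H](C)[C@H]2[C@H]1[C@H](C)C(=O)O[C@]2(C)/C=C(\CC)/C=C/c1ccccc1
A4 | alternative 2 | trimethylsilyl ester of the target (same compound as 31) | CCC1=C[C@@H](C)[C@@H]2C(C)=C[C@@](/C=C/c3ccccc3)(CC)[C@](C)(C(=O)O[Si](C)(C)C)[C@@H]12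
A5 | alternative 3 | ring-B propionyl ketone: methyl cyclohex-3-ene-1-carboxylate with propanoyl on C9 and ethyl on C4 (C4, C7, C8, C9 as in the target) | CCC(=O)[C@H]1[C@H](CC)C(C)=C[C@@](/C=C/c2ccccc2)(CC)[C@]1(C)C(=O)OC
A6 | alternative 3 | methyl ester of the target | CCC1=C[C@@H](C)[C@@H]2C(C)=C[C@@](/C=C/c3ccccc3)(CC)[C@](C)(C(=O)OC)[C@@H]12
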